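Ring B is cut into two three-carbon units: C10–C5–C6 of ring A, stored as a cyclopropane in which C6 bridges C5 and C10, and C7–C8(=C17)–C9, stored as a 2-(silylmethyl) enal. In one Lewis-acid operation the strained C6–C10 bond opens onto the aldehyde carbon C7 and the unmasked allylsilane closes C9 onto the new C10 cation, forming C6–C7 and C9–C10, the trans ring fusion, C9 and the C8 methylene together. The step exploits the exocyclic methylene at C8 of ring B, flanked by oxygenated C7 and by C9, and the 1,3-relationship of C6 and C10 across C5. Oxidation state adjustment at C7 and a Negishi methylalumination complete the target.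

Key step: step 11

Remark: the target is read as methyl 7β-acetoxy-15-hydroxylabda-8(17),13E-dien-19-oate (4S,5R,7S,9R,10R); labdane atom numbers and α/β (usual labdane drawing) are used for all intermediates.

Step 1
Reactants: 1 3-methylcyclohex-2-en-1-one
Product: 2 (S)-3-methylcyclohex-2-en-1-ol
Conditions: (R)-2-methyl-CBS-oxazaborolidine (10 mol %), catecholborane, toluene, −78 °C; then 1 M NaOH
Reagents that add atoms: none
Why: Corey–Bakshi–Shibata reduction, in which the alkenyl arm of the enone acts as the large group so that the (R)-catalyst should deliver hydride to the face that gives the (S)-carbinol.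

Step 2
Reactants: 2 (S)-3-methylcyclohex-2-en-1-ol
Product: 3 (1R,2S,6S)-6-methylbicyclo[4.1.0]heptan-2-ol
Conditions: Et2Zn, CH2I2, CH2Cl2, 0 °C → rt
Reagents that add atoms: diiodomethane ICI
Why: Hydroxyl-directed Simmons–Smith (Furukawa) cyclopropanation, in which the zinc alkoxide delivers CH2 to the alkene face syn to the hydroxyl and so sets both cyclopropane carbons (later C5 and C10) with C6 on the β face.

Step 3
Reactants: 3 (1R,2S,6S)-6-methylbicyclo[4.1.0]heptan-2-ol
Product: 4 (1R,6S)-6-methylbicyclo[4.1.0]heptan-2-one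
Conditions: Dess–Martin periodinane, NaHCO3, CH2Cl2, rt
Reagents that add atoms: none
Why: Dess–Martin oxidation of the secondary carbinol, which leaves the two cyclopropane stereocentres untouched.

Step 4
Reactants: 4 (1R,6S)-6-methylbicyclo[4.1.0]heptan-2-one
Product: 6 (1R,6S)-6-methylbicyclo[4.1.0]hept-2-en-2-yl trifluoromethanesulfonate, via lithium enolate 5 (not isolated)
Conditions: LiN(SiMe3)2, THF, −78 °C; then PhNTf2, −78 → 0 °C
Reagents that add atoms: N-phenylbis(trifluoromethanesulfonimide) FC(F)(F)S(=O)(=O)N(c1ccccc1)S(=O)(=O)C(F)(F)F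
Why: Enol triflate formation, with enolisation possible only away from the cyclopropane bridgehead, so a single regioisomer should form.

Step 5
Reactants: 6 (1R,6S)-6-methylbicyclo[4.1.0]hept-2-en-2-yl trifluoromethanesulfonate
Product: 7 methyl (1R,6S)-6-methylbicyclo[4.1.0]hept-2-ene-2-carboxylate
Conditions: Pd(OAc)2 (5 mol %), PPh3, CO (1 atm), MeOH, Et3N, DMF, 60 °C
Reagents that add atoms: carbon monoxide [C-]#[O+]; methanol CO
Why: Palladium-catalysed methoxycarbonylation of an enol triflate (oxidative addition to zerovalent palladium, CO insertion, methanolysis) installs the C19 ester carbon.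

Step 6
Reactants: 7 methyl (1R,6S)-6-methylbicyclo[4.1.0]hept-2-ene-2-carboxylate
Product: 9 methyl (1R,2S,6S)-2,6-dimethylbicyclo[4.1.0]heptane-2-carboxylate, via lithium ester enolate 8 (not isolated)
Conditions: LiBH(s-Bu)3, THF, −78 °C; then MeI, DMPU, −78 → 0 °C
Reagents that add atoms: iodomethane CI
Why: Reductive alkylation (conjugate hydride addition, then enolate methylation), in which MeI should approach the enolate on the face opposite the cyclopropane methylene, setting C4 with the ester cis to C6.

Step 7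
Reactants: 10 3-(trimethylsilyl)propan-1-ol
Product: 11 3-(trimethylsilyl)propanal
Conditions: Dess–Martin periodinane, CH2Cl2, rt
Reagents that add atoms: none
Why: Dess–Martin oxidation of a primary alcohol to the aldehyde without over-oxidation.

Step 8
Reactants: 11 3-(trimethylsilyl)propanal
Product: 12 N-cyclohexyl-3-(trimethylsilyl)propan-1-imine
Conditions: cyclohexylamine, MgSO4, Et2O, 0 °C → rt
Reagents that add atoms: cyclohexylamine NC1CCCCC1
Why: Imine condensation, which turns the aldehyde into a metalatable aza-enolate precursor for a directed aldol.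

Step 9
Reactants: 13 pent-4-yn-1-ol
Product: 14 pent-4-ynal
Conditions: Dess–Martin periodinane, NaHCO3, CH2Cl2, 0 °C → rt
Reagents that add atoms: none
Why: Dess–Martin oxidation of the primary alcohol; the terminal alkyne is inert.

Step 10
Reactants: 12 N-cyclohexyl-3-(trimethylsilyl)propan-1-imine; 14 pent-4-ynal
Product: 17 (2Z)-2-[(trimethylsilyl)methyl]hept-2-en-6-ynal, via lithium aza-enolate 15 (not isolated), via lithium aldolate imine 16 (not isolated)
Conditions: LiN(i-Pr)2, THF, −78 °C; 14, −78 °C; then aq. oxalic acid, THF, rt → 50 °C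
Reagents that add atoms: water O
Why: Wittig directed aldol condensation through the metalated imine, where acidic hydrolysis and dehydration should give the thermodynamically favoured enal with the chain trans to CHO (2Z by the CIP rules because of silicon).

Step 11
Reactants: 9 methyl (1R,2S,6S)-2,6-dimethylbicyclo[4.1.0]heptane-2-carboxylate; 17 (2Z)-2-[(trimethylsilyl)methyl]hept-2-en-6-ynal
Product: 19 methyl (1S,4aR,5R,8aR)-5-(but-3-yn-1-yl)-7-hydroxy-1,4a-dimethyl-6-methylidenedecahydronaphthalene-1-carboxylate (both C7 epimers), via trimethylsilyl ether 18 (not isolated)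
Conditions: Me3SiOTf (20 mol %), 2,6-di-tert-butyl-4-methylpyridine (30 mol %), CH2Cl2, −78 → −30 °C; then 1 M HCl, THF, 0 °C
Reagents that add atoms: none
Why: Proposed new method: O-silylation of enal 17 gives a siloxyallyl cation that is attacked at C7 by the strained C6–C10 σ-bond of 9 through its unsubstituted carbon C6 (Markovnikov opening, positive charge on tertiary C10 and not on C5, which is secondary and next to the ester-bearing C4); this turns the enal-deactivated silane into a free allylsilane whose C9 captures C10, and transfer of Me3Si+ to the next aldehyde oxygen leaves the C8=C17 methylene and keeps the silyl triflate catalytic. The closest known reaction types are the electrophilic Markovnikov ring opening of alkylcyclopropanes (protolytic, mercurative, acylative), the Lewis acid homoallylation of aldehydes by cyclopropylmethylstannanes, the formal [3+3] annulation of donor–acceptor cyclopropanes with 2-(chloromethyl)allylsilanes and the allylsilane-terminated cation–olefin cyclisation. Ring B closes in a 6-endo-trig Sakurai-type mode through a chair. C5 is carried over from 9; C10 is set by attack of C9 anti to the departing C6, on the α face (the β face is also covered by the axial C19 ester), which gives the trans ring fusion; C9 follows from the 2Z geometry of 17, which places the butynyl chain equatorial; C7 arises in the intermolecular first bond formation, is not expected to be controlled and is corrected in steps 12 and 13. The step needs 1,2- over 1,4-attack on the siloxyallyl cation and needs the cyclopropane to be the best nucleophile present, which is why the side chain of 17 is kept as a terminal alkyne, its allylsilane stays conjugated to the carbonyl until C7 has reacted, and a hindered pyridine removes adventitious TfOH.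

Step 12
Reactants: 19 methyl (1S,4aR,5R,8aR)-5-(but-3-yn-1-yl)-7-hydroxy-1,4a-dimethyl-6-methylidenedecahydronaphthalene-1-carboxylate (both C7 epimers)
Product: 20 methyl (1S,4aR,5R,8aR)-5-(but-3-yn-1-yl)-1,4a-dimethyl-6-methylidene-7-oxodecahydronaphthalene-1-carboxylate
Conditions: Dess–Martin periodinane, NaHCO3, CH2Cl2, rt
Reagents that add atoms: none
Why: Dess–Martin oxidation of the allylic alcohols converges both C7 epimers on one α-methylene ketone.

Step 13
Reactants: 20 methyl (1S,4aR,5R,8aR)-5-(but-3-yn-1-yl)-1,4a-dimethyl-6-methylidene-7-oxodecahydronaphthalene-1-carboxylate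
Product: 21 methyl (1S,4aR,5R,7S,8aR)-5-(but-3-yn-1-yl)-7-hydroxy-1,4a-dimethyl-6-methylidenedecahydronaphthalene-1-carboxylate
Conditions: NaBH4, CeCl3·7H2O, MeOH, −78 °C
Reagents that add atoms: none
Why: Luche reduction, 1,2-selective on the enone, in which the small hydride should add axially from the α face (only H5 and H9 are syn-axial there) to give the equatorial 7β-alcohol.

Step 14
Reactants: 21 methyl (1S,4aR,5R,7S,8aR)-5-(but-3-yn-1-yl)-7-hydroxy-1,4a-dimethyl-6-methylidenedecahydronaphthalene-1-carboxylate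
Product: 22 methyl (1S,4aR,5R,7S,8aR)-7-acetoxy-5-(but-3-yn-1-yl)-1,4a-dimethyl-6-methylidenedecahydronaphthalene-1-carboxylate
Conditions: Ac2O, pyridine, DMAP (cat.), CH2Cl2, rt
Reagents that add atoms: acetic anhydride CC(=O)OC(C)=O
Why: DMAP-catalysed acylation of the unhindered equatorial secondary alcohol with retention at C7.

Step 15
Reactants: 22 methyl (1S,4aR,5R,7S,8aR)-7-acetoxy-5-(but-3-yn-1-yl)-1,4a-dimethyl-6-methylidenedecahydronaphthalene-1-carboxylate
Product: 24 methyl (1S,4aR,5R,7S,8aR)-7-acetoxy-5-[(3E)-5-hydroxy-3-methylpent-3-en-1-yl]-1,4a-dimethyl-6-methylidenedecahydronaphthalene-1-carboxylate, via alkenyldimethylalane 23 (not isolated)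
Conditions: AlMe3, Cp2ZrCl2 (20 mol %), H2O (1 equiv), CH2Cl2, −30 °C; then (CH2O)n, −30 °C → rt; aq. potassium sodium tartrate
Reagents that add atoms: trimethylaluminium C[Al](C)C; formaldehyde (from paraformaldehyde) C=O
Why: Negishi zirconium-catalysed methylalumination, a syn addition of Me–Al across the terminal alkyne (Me to C13, Al to C14) that fixes the 13E geometry, followed by trapping of the alkenylalane with formaldehyde with retention.

Compound list
1 | 3-methylcyclohex-2-en-1-one | CC1=CC(=O)CCC1 | starting material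
2 | (S)-3-methylcyclohex-2-en-1-ol | O[C@H]1CCCC(C)=C1 | intermediate
3 | (1R,2S,6S)-6-methylbicyclo[4.1.0]heptan-2-ol | C1[C@@H]2[C@@]1(C)CCC[C@@H]2O | intermediate
4 | (1R,6S)-6-methylbicyclo[4.1.0]heptan-2-one | C1[C@@H]2[C@@]1(C)CCCC2=O | intermediate
5 | lithium (1R,6S)-6-methylbicyclo[4.1.0]hept-2-en-2-olate (not isolated) | C1[C@@H]2[C@@]1(C)CCC=C2O[Li] | intermediate
6 | (1R,6S)-6-methylbicyclo[4.1.0]hept-2-en-2-yl trifluoromethanesulfonate | C1[C@@H]2[C@@]1(C)CCC=C2OS(=O)(=O)C(F)(F)F | intermediate
7 | methyl (1R,6S)-6-methylbicyclo[4.1.0]hept-2-ene-2-carboxylate | C1[C@@H]2[C@@]1(C)CCC=C2C(=O)OC | intermediate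
8 | lithium ester enolate (O-lithio ketene acetal) from 1,4-hydride addition to 7 (not isolated) | C1[C@@H]2[C@@]1(C)CCCC2=C(OC)O[Li] | intermediate
9 | methyl (1R,2S,6S)-2,6-dimethylbicyclo[4.1.0]heptane-2-carboxylate | C1[C@@H]2[C@@]1(C)CCC[C@]2(C)C(=O)OC | intermediate
10 | 3-(trimethylsilyl)propan-1-ol | C[Si](C)(C)CCCO | starting material
11 | 3-(trimethylsilyl)propanal | C[Si](C)(C)CCC=O | intermediate
12 | N-cyclohexyl-3-(trimethylsilyl)propan-1-imine | C[Si](C)(C)CCC=NC1CCCCC1 | intermediate
13 | pent-4-yn-1-ol | C#CCCCO | starting material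
14 | pent-4-ynal | C#CCCC=O | intermediate
15 | lithium N-cyclohexyl-N-[3-(trimethylsilyl)prop-1-en-1-yl]amide (not isolated) | C[Si](C)(C)CC=CN([Li])C1CCCCC1 | intermediate
16 | lithium alkoxide of N-cyclohexyl-3-hydroxy-2-[(trimethylsilyl)methyl]hept-6-yn-1-imine (not isolated) | C#CCCC(O[Li])C(C[Si](C)(C)C)C=NC1CCCCC1 | intermediate
17 | (2Z)-2-[(trimethylsilyl)methyl]hept-2-en-6-ynal | C#CCC/C=C(/C=O)C[Si](C)(C)C | intermediate
18 | methyl (1S,4aR,5R,8aR)-5-(but-3-yn-1-yl)-1,4a-dimethyl-6-methylidene-7-[(trimethylsilyl)oxy]decahydronaphthalene-1-carboxylate, both C7 epimers (not isolated) | C=C1C(O[Si](C)(C)C)C[C@@H]2[C@](C)(CCC[C@]2(C)C(=O)OC)[C@H]1CCC#C | intermediate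
19 | methyl (1S,4aR,5R,8aR)-5-(but-3-yn-1-yl)-7-hydroxy-1,4a-dimethyl-6-methylidenedecahydronaphthalene-1-carboxylate, both C7 epimers | C=C1C(O)C[C@@H]2[C@](C)(CCC[C@]2(C)C(=O)OC)[C@H]1CCC#C | intermediate
20 | methyl (1S,4aR,5R,8aR)-5-(but-3-yn-1-yl)-1,4a-dimethyl-6-methylidene-7-oxodecahydronaphthalene-1-carboxylate | C=C1C(=O)C[C@@H]2[C@](C)(CCC[C@]2(C)C(=O)OC)[C@H]1CCC#C | intermediate
21 | methyl (1S,4aR,5R,7S,8aR)-5-(but-3-yn-1-yl)-7-hydroxy-1,4a-dimethyl-6-methylidenedecahydronaphthalene-1-carboxylate | C=C1[C@@H](O)C[C@@H]2[C@](C)(CCC[C@]2(C)C(=O)OC)[C@H]1CCC#C | intermediate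
22 | methyl (1S,4aR,5R,7S,8aR)-7-acetoxy-5-(but-3-yn-1-yl)-1,4a-dimethyl-6-methylidenedecahydronaphthalene-1-carboxylate | C=C1[C@@H](OC(C)=O)C[C@@H]2[C@](C)(CCC[C@]2(C)C(=O)OC)[C@H]1CCC#C | intermediate
23 | methyl (1S,4aR,5R,7S,8aR)-7-acetoxy-5-[(3E)-4-(dimethylalumanyl)-3-methylbut-3-en-1-yl]-1,4a-dimethyl-6-methylidenedecahydronaphthalene-1-carboxylate (not isolated) | C=C1[C@@H](OC(C)=O)C[C@@H]2[C@](C)(CCC[C@]2(C)C(=O)OC)[C@H]1CC/C(C)=C/[Al](C)C | intermediate
24 | methyl (1S,4aR,5R,7S,8aR)-7-acetoxy-5-[(3E)-5-hydroxy-3-methylpent-3-en-1-yl]-1,4a-dimethyl-6-methylidenedecahydronaphthalene-1-carboxylate (CNP0329157.1) | C=C1[C@@H](OC(C)=O)C[C@@H]2[C@](C)(CCC[C@]2(C)C(=O)OC)[C@H]1CC/C(C)=C/CO | target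

Total step count: 15. Longest linear sequence: 11 steps (steps 1–6, then 11–15); steps 7–10 build the second fragment.

Steps most likely to fail

Step 11 (proposed new method): the unactivated cyclopropane σ-bond may be too weak a nucleophile for the siloxyallyl cation, so that proton-initiated opening of 9 or oligomerisation of 17 outruns the annulation. The fallback makes the same two bonds one after the other with known reactions, setting out from 9 and 17. Oxymercuration of the cyclopropane of 9 (Hg(O2CCF3)2, THF/H2O, then NaCl; mercury on C6, hydroxyl on C10 with inversion) should give methyl (1S,2S,3S)-2-[(chloromercurio)methyl]-3-hydroxy-1,3-dimethylcyclohexane-1-carboxylate F1. Iodinolysis (I2, CH2Cl2) should give methyl (1S,2S,3S)-3-hydroxy-2-(iodomethyl)-1,3-dimethylcyclohexane-1-carboxylate F2. Iodine–lithium exchange (t-BuLi, Et2O, −78 °C) should give the O,C-dilithiated alkoxide–alkyllithium F3, which adds 1,2 to 17 to give the diol methyl (1S,2S,3S)-3-hydroxy-2-{(3Z)-2-hydroxy-3-[(trimethylsilyl)methyl]oct-3-en-7-yn-1-yl}-1,3-dimethylcyclohexane-1-carboxylate F4 (both carbinol epimers). SnCl4 (CH2Cl2, −78 °C) then ionises the tertiary alcohol and the allylsilane closes ring B (allylsilane-terminated cation–olefin cyclisation), which comes back to the route at 19.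

Step 15: the C7 acetate may be cleaved by the methylaluminium reagents, or the alkenylalane may be trapped only sluggishly by formaldehyde. The fallback sets out from 21, before acetylation. The same zirconium-catalysed methylalumination (AlMe3, Cp2ZrCl2, CH2Cl2) on the free alcohol should give the alkenylalane as its C7 dimethylaluminium alkoxide F5. Iodinolysis (I2, THF, −30 °C) should give methyl (1S,4aR,5R,7S,8aR)-7-hydroxy-5-[(3E)-4-iodo-3-methylbut-3-en-1-yl]-1,4a-dimethyl-6-methylidenedecahydronaphthalene-1-carboxylate F6. Acetylation (Ac2O, pyridine, DMAP) should give methyl (1S,4aR,5R,7S,8aR)-7-acetoxy-5-[(3E)-4-iodo-3-methylbut-3-en-1-yl]-1,4a-dimethyl-6-methylidenedecahydronaphthalene-1-carboxylate F7. Stille coupling with (tributylstannyl)methanol (Pd(PPh3)4, dioxane, 90 °C) installs the hydroxymethyl group and comes back at 24.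

Step 6: the borohydride may add 1,2 to the ester instead of 1,4, or the one-pot methylation may stall. The fallback sets out from 7. Copper hydride conjugate reduction with Stryker's reagent ([CuH(PPh3)]6, benzene, H2O, rt) should give the saturated ester methyl (1S,6S)-6-methylbicyclo[4.1.0]heptane-2-carboxylate F8 (C2 epimers). Separate deprotonation (LiN(i-Pr)2, THF, −78 °C) to enolate 8 and methylation with MeI anti to the cyclopropane comes back at 9.

Further compounds
F1 | step 11 | methyl (1S,2S,3S)-2-[(chloromercurio)methyl]-3-hydroxy-1,3-dimethylcyclohexane-1-carboxylate | Cl[Hg]C[C@@H]1[C@@](C)(O)CCC[C@]1(C)C(=O)OC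
F2 | step 11 | methyl (1S,2S,3S)-3-hydroxy-2-(iodomethyl)-1,3-dimethylcyclohexane-1-carboxylate | IC[C@@H]1[C@@](C)(O)CCC[C@]1(C)C(=O)OC
F3 | step 11 | O,C-dilithiated alkoxide–alkyllithium from F2 | [Li]C[C@@H]1[C@@](C)(O[Li])CCC[C@]1(C)C(=O)OC
F4 | step 11 | methyl (1S,2S,3S)-3-hydroxy-2-{(3Z)-2-hydroxy-3-[(trimethylsilyl)methyl]oct-3-en-7-yn-1-yl}-1,3-dimethylcyclohexane-1-carboxylate (both carbinol epimers) | C#CCC/C=C(/C(O)C[C@@H]1[C@@](C)(O)CCC[C@]1(C)C(=O)OC)C[Si](C)(C)C
F5 | step 15 | alkenyldimethylalane of 21 as its C7 dimethylaluminium alkoxide | C=C1[C@@H](O[Al](C)C)C[C@@H]2[C@](C)(CCC[C@]2(C)C(=O)OC)[C@H]1CC/C(C)=C/[Al](C)C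
F6 | step 15 | methyl (1S,4aR,5R,7S,8aR)-7-hydroxy-5-[(3E)-4-iodo-3-methylbut-3-en-1-yl]-1,4a-dimethyl-6-methylidenedecahydronaphthalene-1-carboxylate | C=C1[C@@H](O)C[C@@H]2[C@](C)(CCC[C@]2(C)C(=O)OC)[C@H]1CC/C(C)=C/I
F7 | step 15 | methyl (1S,4aR,5R,7S,8aR)-7-acetoxy-5-[(3E)-4-iodo-3-methylbut-3-en-1-yl]-1,4a-dimethyl-6-methylidenedecahydronaphthalene-1-carboxylate | C=C1[C@@H](OC(C)=O)C[C@@H]2[C@](C)(CCC[C@]2(C)C(=O)OC)[C@H]1CC/C(C)=C/I
F8 | step 6 | methyl (1S,6S)-6-methylbicyclo[4.1.0]heptane-2-carboxylate (C2 epimers) | C1[C@@H]2[C@@]1(C)CCCC2C(=O)OC
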